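**Plan**

- Retrosynthesis: the two O-protecting groups are removed last; ring C is then cut at C4a–C4, C4–C3 and O1–C2, giving a ring A 2-iodophenol, carbon monoxide (as C4) and a ring B arylacetylene.
- Enabling feature: C4 is a carbonyl carbon lying between C4a of ring A and the C3=C2 unit that bears ring B, and O1 sits on C8a next to C4a, so ring C is an aryl–CO–alkyne assembly closed by a phenol oxygen.
- Ring A piece: carbamoylation of the aldehyde phenol, Baeyer–Villiger oxygenation (future 5-O, capped as MOM ether), carbamate-directed lithiation and iodination, carbamate hydrolysis.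
- Ring B piece: 4-O-benzylation, double methylation, Ohira–Bestmann alkynylation.
- Forward order: rings A and B come from the two aldehydes; ring C is the only ring made (step 9); MOM and benzyl removal follow.
- Stereochemistry: the target has no stereocentre and no stereogenic double bond, so nothing has to be set.

Key step: step 9

Remark on the chemistry: the 5-oxygen is carried through the annulation as a methoxymethyl ether and the 4'-oxygen as a benzyl ether, so the end game needs no Lewis-acid demethylation beside the four methoxy groups that must stay. Both aldehydes and carbon monoxide are taken as commercial.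

**Route**

Step 1
Reactants: 1 3-hydroxy-4,5-dimethoxybenzaldehyde
Product: 2 5-formyl-2,3-dimethoxyphenyl N,N-diethylcarbamate
Conditions: Et2NCOCl (1.2 equiv), K2CO3 (1.5 equiv), MeCN, reflux
Reagents that add atoms: N,N-diethylcarbamoyl chloride, CCN(CC)C(Cl)=O
Why: O-carbamoylation of the phenoxide (acyl substitution at the carbamoyl chloride) installs the group that later directs ortho-lithiation and keeps this oxygen, the future O1, distinct from the oxygen introduced in step 2.

Step 2
Reactants: 2 5-formyl-2,3-dimethoxyphenyl N,N-diethylcarbamate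
Product: 4 5-hydroxy-2,3-dimethoxyphenyl N,N-diethylcarbamate, via aryl formate 3 (not isolated)
Conditions: mCPBA (1.3 equiv), CH2Cl2, 0 °C to rt; then K2CO3 (cat.), MeOH, rt
Reagents that add atoms: mCPBA (3-chloroperoxybenzoic acid), OOC(=O)c1cccc(Cl)c1
Why: Baeyer–Villiger (Dakin-type) oxidation, in which the electron-rich aryl group (para to a methoxy group) migrates in the Criegee adduct to give the aryl formate; mild methanolysis cleaves the formate while the far less electrophilic diethylcarbamate stays.

Step 3
Reactants: 4 5-hydroxy-2,3-dimethoxyphenyl N,N-diethylcarbamate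
Product: 5 2,3-dimethoxy-5-(methoxymethoxy)phenyl N,N-diethylcarbamate
Conditions: MOMCl (1.5 equiv), iPr2NEt (2 equiv), CH2Cl2, 0 °C to rt
Reagents that add atoms: chloromethyl methyl ether, COCCl
Why: Williamson-type O-alkylation gives an acetal ether that is stable to base and organolithiums, supports the coming metalation as a second director, and can be taken off with mild acid to reveal the 5-hydroxyl.

Step 4
Reactants: 5 2,3-dimethoxy-5-(methoxymethoxy)phenyl N,N-diethylcarbamate
Product: 7 2-iodo-5,6-dimethoxy-3-(methoxymethoxy)phenyl N,N-diethylcarbamate, via aryllithium 6 (not isolated)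
Conditions: sBuLi (1.2 equiv), TMEDA (1.2 equiv), THF, −78 °C; then I2 (1.3 equiv), THF, −78 °C to rt
Reagents that add atoms: iodine, II
Why: Directed ortho-metalation, in which the carbamate (the strongest oxygen director) and the MOM ether cooperate on the single C–H between them, so that site should be lithiated in preference to the C–H between OMOM and OMe; iodine traps the aryllithium at −78 °C before an anionic ortho-Fries shift can set in.

Step 5
Reactants: 7 2-iodo-5,6-dimethoxy-3-(methoxymethoxy)phenyl N,N-diethylcarbamate
Product: 8 2-iodo-5,6-dimethoxy-3-(methoxymethoxy)phenol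
Conditions: NaOH (10 equiv), EtOH–H2O, reflux; then aq. NH4Cl to pH 6–7
Reagents that add atoms: none
Why: Base hydrolysis of the aryl carbamate (acyl substitution by hydroxide) frees the phenoxide, while the MOM acetal, the methyl ethers and the electron-rich aryl iodide are inert to hydroxide; the near-neutral work-up keeps the MOM group.

Step 6
Reactants: 9 2,3,4-trihydroxybenzaldehyde
Product: 10 4-benzyloxy-2,3-dihydroxybenzaldehyde
Conditions: BnBr (1.0 equiv), NaHCO3 (1.5 equiv), NaI (cat.), DMF, 40 °C
Reagents that add atoms: benzyl bromide, BrCc1ccccc1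
Why: Regioselective Williamson etherification, since a hydrogencarbonate base ionises mainly the 4-hydroxyl (the most acidic, para to the formyl group) and the 2-hydroxyl is held in a hydrogen bond to the carbonyl.

Step 7
Reactants: 10 4-benzyloxy-2,3-dihydroxybenzaldehyde
Product: 11 4-benzyloxy-2,3-dimethoxybenzaldehyde
Conditions: MeI (3 equiv), K2CO3 (3 equiv), DMF, 40 °C
Reagents that add atoms: iodomethane, CI
Why: Williamson methylation of both remaining phenols, under carbonate in DMF strong enough to alkylate the hydrogen-bonded 2-hydroxyl as well.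

Step 8
Reactants: 11 4-benzyloxy-2,3-dimethoxybenzaldehyde
Product: 12 1-benzyloxy-4-ethynyl-2,3-dimethoxybenzene
Conditions: dimethyl (1-diazo-2-oxopropyl)phosphonate (1.3 equiv), K2CO3 (2 equiv), MeOH, rt
Reagents that add atoms: dimethyl (1-diazo-2-oxopropyl)phosphonate, CC(=O)C(=[N+]=[N-])P(=O)(OC)OC
Why: Ohira–Bestmann (Seyferth–Gilbert) homologation, in which methanolysis of the reagent gives the diazomethylphosphonate anion; its Horner–Wadsworth–Emmons-type addition, loss of N2 and 1,2-shift turn the non-enolisable aldehyde into the terminal alkyne under mild base.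

Step 9
Reactants: 8 2-iodo-5,6-dimethoxy-3-(methoxymethoxy)phenol, 12 1-benzyloxy-4-ethynyl-2,3-dimethoxybenzene, 13 carbon monoxide
Product: 16 4'-benzyloxy-7,8,2',3'-tetramethoxy-5-(methoxymethoxy)flavone, via hydroxyaryl ynone 14 (not isolated), via enaminone 15 (not isolated)
Conditions: PdCl2(dppf) (5 mol %), CO (20 bar), Et2NH, 120 °C, autoclave
Reagents that add atoms: none
Why: Zerovalent palladium, formed from PdCl2(dppf) in the amine, adds oxidatively to the C–I bond of 8, CO inserts to give an aroylpalladium species, and coupling with the acetylide of 12 makes C4a–C4 and C4–C3 in ynone 14. Et2NH adds to the ynone to give enaminone 15, whose amine-bearing carbon (C2) is attacked by the phenol oxygen with loss of the amine, so ring C closes by a 6-endo-trig addition–elimination that forms O1–C2. The closest known reaction type is the carbonylative Sonogashira coupling of 2-iodophenols with terminal alkynes under palladium catalysis, which runs on to flavones in secondary-amine media. No stereocentre is created. The step needs six-membered closure to beat the 5-exo-dig closure of the ynone (aurone formation) and CO insertion to beat direct alkyne coupling; the enaminone pathway and the CO pressure should secure these. Regiochemistry is fixed by the substrate, because the iodine-bearing carbon has only one free hydroxyl beside it (its other neighbour oxygen is MOM-capped), so the oxygen next to the future 8-methoxy group becomes O1.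

Step 10
Reactants: 16 4'-benzyloxy-7,8,2',3'-tetramethoxy-5-(methoxymethoxy)flavone
Product: 17 4'-benzyloxy-5-hydroxy-7,8,2',3'-tetramethoxyflavone
Conditions: HCl (1.25 M in MeOH), THF, 50 °C
Reagents that add atoms: none
Why: Acid-catalysed acetal methanolysis removes the MOM group, helped by the hydrogen bond of the freed 5-hydroxyl to the C4 carbonyl; benzyl and methyl aryl ethers do not react with dilute methanolic HCl.

Step 11
Reactants: 17 4'-benzyloxy-5-hydroxy-7,8,2',3'-tetramethoxyflavone
Product: 18 5,4'-dihydroxy-7,8,2',3'-tetramethoxyflavone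
Conditions: H2 (1 atm), 10% Pd/C, EtOAc–MeOH, rt
Reagents that add atoms: none
Why: Catalytic hydrogenolysis of the benzylic C–O bond over palladium on carbon frees the 4'-hydroxyl; at one atmosphere and with monitoring of hydrogen uptake the C2–C3 bond of the pyranone, conjugated to both aryl rings, should not be reduced.

**Compound list**

1 | 3-hydroxy-4,5-dimethoxybenzaldehyde | COc1cc(C=O)cc(O)c1OC | starting material
2 | 5-formyl-2,3-dimethoxyphenyl N,N-diethylcarbamate | CCN(CC)C(=O)Oc1cc(C=O)cc(OC)c1OC | intermediate
3 | 3-(diethylcarbamoyloxy)-4,5-dimethoxyphenyl formate | CCN(CC)C(=O)Oc1cc(OC=O)cc(OC)c1OC | intermediate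
4 | 5-hydroxy-2,3-dimethoxyphenyl N,N-diethylcarbamate | CCN(CC)C(=O)Oc1cc(O)cc(OC)c1OC | intermediate
5 | 2,3-dimethoxy-5-(methoxymethoxy)phenyl N,N-diethylcarbamate | CCN(CC)C(=O)Oc1cc(OCOC)cc(OC)c1OC | intermediate
6 | [2-(diethylcarbamoyloxy)-3,4-dimethoxy-6-(methoxymethoxy)phenyl]lithium | CCN(CC)C(=O)Oc1c([Li])c(OCOC)cc(OC)c1OC | intermediate
7 | 2-iodo-5,6-dimethoxy-3-(methoxymethoxy)phenyl N,N-diethylcarbamate | CCN(CC)C(=O)Oc1c(I)c(OCOC)cc(OC)c1OC | intermediate
8 | 2-iodo-5,6-dimethoxy-3-(methoxymethoxy)phenol | COCOc1cc(OC)c(OC)c(O)c1I | intermediate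
9 | 2,3,4-trihydroxybenzaldehyde | O=Cc1ccc(O)c(O)c1O | starting material
10 | 4-benzyloxy-2,3-dihydroxybenzaldehyde | O=Cc1ccc(OCc2ccccc2)c(O)c1O | intermediate
11 | 4-benzyloxy-2,3-dimethoxybenzaldehyde | COc1c(C=O)ccc(OCc2ccccc2)c1OC | intermediate
12 | 1-benzyloxy-4-ethynyl-2,3-dimethoxybenzene | C#Cc1ccc(OCc2ccccc2)c(OC)c1OC | intermediate
13 | carbon monoxide | [C-]#[O+] | starting material
14 | 3-(4-benzyloxy-2,3-dimethoxyphenyl)-1-[2-hydroxy-3,4-dimethoxy-6-(methoxymethoxy)phenyl]prop-2-yn-1-one | COCOc1cc(OC)c(OC)c(O)c1C(=O)C#Cc1ccc(OCc2ccccc2)c(OC)c1OC | intermediate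
15 | (E)-3-(4-benzyloxy-2,3-dimethoxyphenyl)-3-(diethylamino)-1-[2-hydroxy-3,4-dimethoxy-6-(methoxymethoxy)phenyl]prop-2-en-1-one | COCOc1cc(OC)c(OC)c(O)c1C(=O)/C=C(/N(CC)CC)c1ccc(OCc2ccccc2)c(OC)c1OC | intermediate
16 | 4'-benzyloxy-7,8,2',3'-tetramethoxy-5-(methoxymethoxy)flavone | COCOc1cc(OC)c(OC)c2oc(-c3ccc(OCc4ccccc4)c(OC)c3OC)cc(=O)c12 | intermediate
17 | 4'-benzyloxy-5-hydroxy-7,8,2',3'-tetramethoxyflavone | COc1cc(O)c2c(=O)cc(-c3ccc(OCc4ccccc4)c(OC)c3OC)oc2c1OC | intermediate
18 | 5,4'-dihydroxy-7,8,2',3'-tetramethoxyflavone | COc1cc(O)c2c(=O)cc(-c3ccc(O)c(OC)c3OC)oc2c1OC | target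

**Step count**

Total: 11 steps. Longest linear sequence: 8 steps (steps 1–5, 9, 10, 11, from 1); the alkyne branch (steps 6–8) is 3 steps.

**Steps most likely to fail**

1. Step 9. Oxidative addition into the doubly ortho-substituted, electron-rich C–I bond may be slow. Alkyne coupling without CO uptake followed by cycloisomerisation, capture of the aroylpalladium species by diethylamine, or five-membered closure of the ynone could then take over. The fallback uses neither palladium nor CO gas, sets out from 5 and 12 and returns at 16. Alkyne 12 is deprotonated with nBuLi (THF, −78 °C) and acylated with N-methoxy-N-methylcarbamoyl chloride to give the Weinreb amide 3-(4-benzyloxy-2,3-dimethoxyphenyl)-N-methoxy-N-methylprop-2-ynamide F1, whose amide carbon becomes C4. Aryllithium 6, made from 5 as in step 4, is added to F1 at −78 °C, and a cold acidic quench should give the ynone 2-[3-(4-benzyloxy-2,3-dimethoxyphenyl)prop-2-ynoyl]-5,6-dimethoxy-3-(methoxymethoxy)phenyl N,N-diethylcarbamate F2. Et2NH in EtOH adds to the triple bond to give the enaminone 2-[(E)-3-(4-benzyloxy-2,3-dimethoxyphenyl)-3-(diethylamino)prop-2-enoyl]-5,6-dimethoxy-3-(methoxymethoxy)phenyl N,N-diethylcarbamate F3. NaOH in aqueous EtOH at reflux then cleaves the carbamate, and the phenoxide displaces the amine at C2, which rejoins the route at 16.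

2. Step 4. The carbamoyl group may migrate from oxygen to the lithiated carbon (anionic ortho-Fries shift) before the iodine quench, or deprotonation may occur at the other flanked site between the MOM ether and the methoxy group. The fallback replaces metalation by electrophilic substitution, sets out from 5 and returns at 8. The carbamate of 5 is hydrolysed first (NaOH, EtOH–H2O, reflux) to 2,3-dimethoxy-5-(methoxymethoxy)phenol F4. This phenol is iodinated ortho to the hydroxyl with benzyltrimethylammonium dichloroiodate and NaHCO3 in CH2Cl2–MeOH at rt. One ortho position is blocked by a methoxy group, so only the wanted ortho site and the para site are open; iodination at the para site would have to be removed by chromatography.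

3. Step 6. Alkylation may run on to the 3-hydroxyl or to a bis-ether, because the selectivity rests only on the acidity difference between the phenols. The fallback masks the catechol, sets out from 9 and returns at 10. Aldehyde 9 is dissolved in aqueous borax (Na2B4O7) with NaOH, which ties the 2,3-diol up as the cyclic borate sodium 4-formyl-2,2,7-trihydroxy-1,3,2-benzodioxaborol-2-uide F5. The 4-phenoxide left free is benzylated with BnBr (Bu4NBr as phase-transfer catalyst, 40 °C), and acidification breaks the borate to give 10.

Further compounds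
F1 | step 9 | 3-(4-benzyloxy-2,3-dimethoxyphenyl)-N-methoxy-N-methylprop-2-ynamide | CON(C)C(=O)C#Cc1ccc(OCc2ccccc2)c(OC)c1OC
F2 | step 9 | 2-[3-(4-benzyloxy-2,3-dimethoxyphenyl)prop-2-ynoyl]-5,6-dimethoxy-3-(methoxymethoxy)phenyl N,N-diethylcarbamate | CCN(CC)C(=O)Oc1c(C(=O)C#Cc2ccc(OCc3ccccc3)c(OC)c2OC)c(OCOC)cc(OC)c1OC
F3 | step 9 | 2-[(E)-3-(4-benzyloxy-2,3-dimethoxyphenyl)-3-(diethylamino)prop-2-enoyl]-5,6-dimethoxy-3-(methoxymethoxy)phenyl N,N-diethylcarbamate | CCN(CC)C(=O)Oc1c(C(=O)/C=C(/N(CC)CC)c2ccc(OCc3ccccc3)c(OC)c2OC)c(OCOC)cc(OC)c1OC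
F4 | step 4 | 2,3-dimethoxy-5-(methoxymethoxy)phenol | COCOc1cc(O)c(OC)c(OC)c1
F5 | step 6 | sodium 4-formyl-2,2,7-trihydroxy-1,3,2-benzodioxaborol-2-uide | [Na+].O=Cc1ccc(O)c2O[B-](O)(O)Oc12
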